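## The problem

Compound 29 (CNP0268255.3) is a germacranolide. Ring A is the ten-membered carbocycle C1–C10. Ring B is an α-methylene-γ-butyrolactone (O–C6–C7–C11–C12, methylene C13 on C11) fused trans to ring A at C6/C7. Ring C is a cis oxirane on C1/C10, with methyl C14 on C10. The ring also carries a Z trisubstituted C4=C5 olefin (methyl C15), a free allylic hydroxyl on C3, and on O8 the ester of (2R,3R)-2,3-dimethyloxirane-2-carboxylic acid.

Six stereocentres lie on ring A (1R, 3S, 6R, 7R, 8R, 10S) and two in the ester. C6, C7 and C8 are contiguous, so one of them can control the other two. C1/C10 are insulated from this triad by the C9 methylene and need their own reagent control. C3 is remote from everything except the ring itself, and the ester centres come from a separate building block.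

The molecule tolerates little. The methylene lactone is a Michael acceptor, and under base the lactone can migrate from O6 to O8. Both oxiranes are sensitive to acid and Lewis acid. Any C3 carbonyl precursor is β,γ to ring C, and the Z olefin sits in a strained medium ring that is hard to close.

The feature that opens the route is that the lactone α-carbon C11 is bonded to C7, which lies between the two oxygen-bearing carbons C6 and C8. A C7–C8 epoxide next to an O6-bound carbanion can therefore deliver the C7–C11 bond, ring B and the free O8 hydroxyl in one operation.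

## Retrosynthesis

**Ring A, C3–C4.** 29 is opened to the seco aldehyde 28, a Z alkenyl iodide at C4 and an aldehyde at C3. The neighbouring cuts (C2–C3, C5–C6) would need an sp3–sp3 closure or would disturb the lactone. The C3–C4 cut produces the allylic alcohol directly, and the Z geometry can be fixed beforehand in a four-carbon building block. The precursor is acyclic. The forward Nozaki–Hiyama–Kishi closure must tolerate lactone, ester and two oxiranes and must set C3.

**C3 oxidation level and the O8 ester.** 28 comes from alcohol 27 and silyl ether 26. 26 is the ester of hydroxy lactone 20 with epoxy acid 24. The hindered acyl group is attached after ring B exists, because O8 is only freed by the key step. Acid 24 traces through epoxy alcohol 23 and allylic alcohol 22 to angelic acid 21. The Z geometry of 21 becomes the cis relationship of carboxyl and C3 methyl in the oxirane.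

**C11=C13.** 20 is the Horner–Wadsworth–Emmons product of α-phosphono lactone 19 and formaldehyde. An enolate methylenation of a plain lactone would need strong base beside a free hydroxyl and two oxiranes; the phosphonate avoids this.

**C7–C11 and ring B (key cut).** 19 is opened to phosphonoacetate 18, in which C7 and C8 form a trans epoxide and the carbon acid hangs on O6. Intermolecular delivery of an acetate unit to a 2,3-epoxy alcohol would go to C8, so the tether is what directs the carbon to C7. The precursor loses a ring and a stereocentre, and C6, C7 and C8 reduce to one erythro epoxy alcohol. The forward step must be a C-alkylation at C7 with inversion.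

**Ester and C7–C8 epoxide.** 18 is the ester of epoxy alcohol 16 with acid 17. 16 is the Sharpless epoxidation product of bis-allylic alcohol 15, so C7 and C8 derive from C6 and the tartrate together.

**C6–C7.** 15 is cut between the carbinol carbon and the E olefin into enal 4 and alkyne 12. Hydrometalation of 12 gives the E alkenyl nucleophile, and a chiral amino alcohol sets C6. Cutting C5–C6 instead would require a metalated iodoalkene.

**Ring C and the C8–C9 bond.** 12 comes from silylalkyne 11, made by alkylating an acetylide with the triflate 10 of epoxy alcohol 9. 9 is the Sharpless product of the Z allylic alcohol 8. Placing the hydroxyl on C9 lets a reliable allylic epoxidation set C1/C10 instead of an undirected epoxidation of an isolated olefin. 8 comes from enoate 7, the Still–Gennari product of aldehyde 5 and phosphonate 6.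

**Iodo enal.** 4 is the oxidation product of (Z)-iodobutenol 3, made from but-2-yn-1-ol 1 through the cyclic alkenylaluminate 2.

## Roads not taken

**Alternative 1:** The cut is C6–C7, with ring A reached by contraction of a thirteen-membered ring in which O6 is joined to C13 as an allyl ether. In the forward step, tin–lithium exchange at C6 with n-BuLi starts a [2,3]-Wittig shift that forms C6–C7, breaks O–C13 and creates the C11=C13 methylene. It delivers the ring-A alcohol A1.
- Merits: the medium ring is not closed directly, C6 and C7 arise in one concerted event, and C3 is already fixed in A1. On ring formation and C3 it is the better road.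
- Weak points: the stereochemical outcome depends on which macrocyclic transition-state geometry is used, and n-BuLi meets the 1,10-oxirane. A1 still has C12 at the alcohol level, C8 as a PMB ether and two silyl ethers to tell apart, so several oxidation and protecting-group steps follow on the sensitive ring.
- Comparison: the chosen plan sets against it a lactone at the correct oxidation level from the start, C6–C8 from a single epoxide, and no organolithium near an oxirane. It pays with a late ring closure whose C3 outcome is open.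

**Alternative 2:** The cut is O6–C12 and C11–C12 (carbon monoxide). In the forward step, a C6 hydroxyl and a C7 ethynyl group on the complete ten-membered ring take up CO under PdCl2 and thiourea to close ring B with its methylene. The product is A2, the C3 silyl ether of 29.
- Merits: the Michael acceptor appears only at the end, and A2 is one deprotection from the target. In endgame step count and in never exposing the methylene lactone to other reagents it is better.
- Weak points: the key step solves no stereochemical problem. The C6/C7/C8 triad with an ethynyl branch at C7, ring C, the ester and the ring itself must all exist beforehand. Divalent palladium and CO then act next to two oxiranes and a hindered propargylic centre.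
- Comparison: the chosen plan's key step itself creates C7, frees O8 and builds ring B in the open chain, where asymmetric epoxidation is reliable.

**Alternative 3:** The cut is C8–C9. In the forward step, SmI2 reduces a C9 bromide beside a C10 ketone, and the samarium enolate adds to a C8 aldehyde. This closes ring A, sets C8 and gives the β-hydroxy ketone lactone A3.
- Merits: samarium Reformatsky closures are among the most dependable medium-ring closures, and the existing lactone can guide C8 through a chelate. For the ring-forming event it is probably the safer road.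
- Weak points: A3 lacks C13, C14 and ring C. After closure it needs methyl addition to C10 with facial control on a mobile ring, oxirane closure from O1, methylenation of a lactone beside a retro-aldol-prone β-hydroxy ketone, acylation and two deprotections.
- Comparison: the chosen plan closes the ring last with every substituent in place. It accepts a less proven closure in exchange.

Key step: step 11

Assumption: 5, 6 and 17 are taken as purchasable; if 6 or 17 had to be made, one step each would be added (C-methylation of the parent trifluoroethyl phosphonoacetate; partial saponification of triethyl phosphonoacetate). Atom numbers C1–C15 are those defined under "The problem".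

## Route

Step 1
Reactants: 1 but-2-yn-1-ol
Product: 3 (2Z)-3-iodobut-2-en-1-ol, via cyclic alkenylaluminate 2 (not isolated)
Conditions: NaAlH2(OCH2CH2OCH3)2, THF, 0 °C to rt; then I2, THF, −78 to 0 °C
Reagents that add atoms: iodine, II
Why: Alkoxide-directed trans-hydroalumination of the propargylic alcohol places aluminium on the methyl-bearing carbon inside a five-membered chelate, and iodinolysis with retention gives only the Z iodide; this geometry later becomes the Z C4=C5 olefin.

Step 2
Reactants: 3 (2Z)-3-iodobut-2-en-1-ol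
Product: 4 (2Z)-3-iodobut-2-enal
Conditions: MnO2, CH2Cl2, rt, dark
Reagents that add atoms: none
Why: Allylic oxidation with MnO2 is neutral and heterogeneous, so the Z geometry and the C–I bond should persist; the volatile aldehyde is used at once.

Step 3
Reactants: 5 3-[(tert-butyldimethylsilyl)oxy]propanal; 6 ethyl 2-[bis(2,2,2-trifluoroethoxy)phosphoryl]propanoate
Product: 7 ethyl (2Z)-5-[(tert-butyldimethylsilyl)oxy]-2-methylpent-2-enoate
Conditions: KN(SiMe3)2, 18-crown-6, THF, −78 °C
Reagents that add atoms: none
Why: Still–Gennari olefination; the electron-poor phosphonate eliminates faster than the adducts equilibrate, which gives the Z trisubstituted enoate and so the cis relationship of C9 and C2 that ring C needs.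

Step 4
Reactants: 7 ethyl (2Z)-5-[(tert-butyldimethylsilyl)oxy]-2-methylpent-2-enoate
Product: 8 (2Z)-5-[(tert-butyldimethylsilyl)oxy]-2-methylpent-2-en-1-ol
Conditions: iBu2AlH, CH2Cl2, −78 °C
Reagents that add atoms: none
Why: 1,2-Reduction of the enoate by the aluminium hydride gives the allylic alcohol without touching olefin geometry or the silyl ether.

Step 5
Reactants: 8 (2Z)-5-[(tert-butyldimethylsilyl)oxy]-2-methylpent-2-en-1-ol
Product: 9 [(2S,3R)-3-{2-[(tert-butyldimethylsilyl)oxy]ethyl}-2-methyloxiran-2-yl]methanol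
Conditions: Ti(OiPr)4 (10 mol %), L-(+)-diethyl tartrate (12 mol %), t-BuOOH, 4 Å MS, CH2Cl2, −20 °C
Reagents that add atoms: tert-butyl hydroperoxide, CC(C)(C)OO
Why: Sharpless asymmetric epoxidation; with L-(+)-tartrate a Z 2-methylalk-2-en-1-ol is oxidised on the face that gives the (2S,3R) epoxy alcohol, which is 10S,1R of the target, and syn addition keeps C9 and C2 cis.

Step 6
Reactants: 9 [(2S,3R)-3-{2-[(tert-butyldimethylsilyl)oxy]ethyl}-2-methyloxiran-2-yl]methanol
Product: 11 tert-butyldimethyl(2-{(2R,3S)-3-methyl-3-[3-(trimethylsilyl)prop-2-yn-1-yl]oxiran-2-yl}ethoxy)silane, via epoxy triflate 10 (not isolated)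
Conditions: Tf2O, 2,6-lutidine, CH2Cl2, −78 °C; then LiC≡CSiMe3 (from Me3SiC≡CH, n-BuLi), THF–DMPU, −78 to −20 °C
Reagents that add atoms: lithium (trimethylsilyl)acetylide, [Li]C#C[Si](C)(C)C
Why: O-Sulfonylation followed by SN2 alkylation of a lithium acetylide by a primary triflate forms C8–C9; C10 has no hydrogen, so elimination is excluded, and without a Lewis acid the acetylide should leave the oxirane alone at low temperature. No stereocentre is touched.

Step 7
Reactants: 11 tert-butyldimethyl(2-{(2R,3S)-3-methyl-3-[3-(trimethylsilyl)prop-2-yn-1-yl]oxiran-2-yl}ethoxy)silane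
Product: 12 tert-butyldimethyl{2-[(2R,3S)-3-methyl-3-(prop-2-yn-1-yl)oxiran-2-yl]ethoxy}silane
Conditions: K2CO3 (cat.), MeOH, rt
Reagents that add atoms: none
Why: Base-catalysed methanolysis of the alkynyl C–Si bond; the primary silyl ether and the oxirane are stable to these conditions.

Step 8
Reactants: 12 tert-butyldimethyl{2-[(2R,3S)-3-methyl-3-(prop-2-yn-1-yl)oxiran-2-yl]ethoxy}silane; 4 (2Z)-3-iodobut-2-enal
Product: 15 (2Z,4S,5E)-7-[(2S,3R)-3-{2-[(tert-butyldimethylsilyl)oxy]ethyl}-2-methyloxiran-2-yl]-2-iodohepta-2,5-dien-4-ol, via alkenyldicyclohexylborane 13 (not isolated), via alkenylmethylzinc 14 (not isolated)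
Conditions: (c-C6H11)2BH (from BH3·SMe2, cyclohexene), toluene, 0 °C to rt; Me2Zn, (−)-MIB (5 mol %), −78 °C; then 4, −20 to 0 °C
Reagents that add atoms: none
Why: syn-Hydroboration of the terminal alkyne gives the E alkenylborane, boron-to-zinc exchange gives the alkenylzinc, and amino-alcohol-catalysed addition to the aldehyde forms C6–C7. (−)-MIB directs transfer to the Si face of aldehydes, which corresponds to 4S in 15 (6R of the target once C7 bears oxygen); any C6 epimer is removed in step 9.

Step 9
Reactants: 15 (2Z,4S,5E)-7-[(2S,3R)-3-{2-[(tert-butyldimethylsilyl)oxy]ethyl}-2-methyloxiran-2-yl]-2-iodohepta-2,5-dien-4-ol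
Product: 16 (1R,2Z)-1-[(2R,3R)-3-{[(2S,3R)-3-{2-[(tert-butyldimethylsilyl)oxy]ethyl}-2-methyloxiran-2-yl]methyl}oxiran-2-yl]-3-iodobut-2-en-1-ol
Conditions: Ti(OiPr)4 (20 mol %), D-(−)-diisopropyl tartrate (24 mol %), t-BuOOH, 4 Å MS, CH2Cl2, −20 °C
Reagents that add atoms: tert-butyl hydroperoxide, CC(C)(C)OO
Why: Sharpless epoxidation of a secondary allylic alcohol in the matched sense: with D-(−)-tartrate the (S)-carbinol reacts fast and anti to its hydroxyl, giving the erythro epoxy alcohol and so C7 and C8. The C6 epimer is the slow partner. The iodoalkene is electron-poor, cis-substituted and mismatched, so it should stay untouched.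

Step 10
Reactants: 16 (1R,2Z)-1-[(2R,3R)-3-{[(2S,3R)-3-{2-[(tert-butyldimethylsilyl)oxy]ethyl}-2-methyloxiran-2-yl]methyl}oxiran-2-yl]-3-iodobut-2-en-1-ol; 17 2-(diethoxyphosphoryl)acetic acid
Product: 18 (1R,2Z)-1-[(2S,3R)-3-{[(2S,3R)-3-{2-[(tert-butyldimethylsilyl)oxy]ethyl}-2-methyloxiran-2-yl]methyl}oxiran-2-yl]-3-iodobut-2-en-1-yl 2-(diethoxyphosphoryl)acetate
Conditions: DCC, DMAP (cat.), CH2Cl2, 0 °C to rt
Reagents that add atoms: none
Why: Steglich esterification under neutral conditions attaches the carbon acid to O6 and leaves both oxiranes intact; the descriptor at C7 changes only because of CIP priorities.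

Step 11
Reactants: 18 (1R,2Z)-1-[(2S,3R)-3-{[(2S,3R)-3-{2-[(tert-butyldimethylsilyl)oxy]ethyl}-2-methyloxiran-2-yl]methyl}oxiran-2-yl]-3-iodobut-2-en-1-yl 2-(diethoxyphosphoryl)acetate
Product: 19 diethyl {(4R,5S)-4-[(1R)-1-hydroxy-2-{(2S,3R)-3-[2-(tert-butyldimethylsilyloxy)ethyl]-2-methyloxiran-2-yl}ethyl]-5-[(1Z)-2-iodoprop-1-en-1-yl]-2-oxooxolan-3-yl}phosphonate (C11 epimers)
Conditions: NaH (1.1 equiv), THF–DMF, 0 °C to rt; AcOH, 0 °C
Reagents that add atoms: none
Why: NaH removes a proton from the phosphonoacetate CH2 irreversibly, and the carbanion carbon C11 attacks C7 anti to the epoxide C7–O bond, so that C7–C11 and ring B form while the oxygen stays on C8 with its configuration unchanged. The closest known reaction types are the intermolecular opening of epoxides by sodium phosphonoacetate that ends in α-phosphono γ-lactones, and the 5-exo attack on C2 of 2,3-epoxy alcohols by nucleophiles tethered to O1 (carbonates, urethanes). Ring B closes in the 5-exo-tet mode; attack at C8 would be 6-endo and is disfavoured by the three-atom tether. C7 is set by SN2 inversion of the trans epoxide from step 9, so the erythro epoxy alcohol becomes the trans C6/C7 lactone with C11 anti to O8; C11 itself forms as an epimer mixture that step 12 erases. The closure needs the ester in its s-trans form and a nucleophilic lobe in the plane of the new ring; the exocyclic P=O group keeps the carbanion stabilised when it twists out of conjugation with C12=O, which should allow C- over O-alkylation where a plain acetate enolate would fail. The C8 alkoxide is protonated at once by the far more acidic P–CH of the product, so lactone migration to O8, attack on the 1,10-oxirane and cyclopropane formation through attack on phosphorus should not compete at or below room temperature. Quenching with AcOH at 0 °C returns 19.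

Step 12
Reactants: 19 diethyl {(4R,5S)-4-[(1R)-1-hydroxy-2-{(2S,3R)-3-[2-(tert-butyldimethylsilyloxy)ethyl]-2-methyloxiran-2-yl}ethyl]-5-[(1Z)-2-iodoprop-1-en-1-yl]-2-oxooxolan-3-yl}phosphonate (C11 epimers)
Product: 20 (4R,5S)-4-[(1R)-1-hydroxy-2-{(2S,3R)-3-[2-(tert-butyldimethylsilyloxy)ethyl]-2-methyloxiran-2-yl}ethyl]-5-[(1Z)-2-iodoprop-1-en-1-yl]-3-methylideneoxolan-2-one
Conditions: aq. HCHO, K2CO3, THF, 0 °C
Reagents that add atoms: formaldehyde, C=O
Why: Horner–Wadsworth–Emmons olefination; the weak base deprotonates only the phosphonate C–H, both C11 epimers converge on one methylene lactone, and low temperature keeps O8 from attacking C12.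

Step 13
Reactants: 21 angelic acid [(2Z)-2-methylbut-2-enoic acid]
Product: 22 (2Z)-2-methylbut-2-en-1-ol
Conditions: LiAlH4, Et2O, 0 °C
Reagents that add atoms: none
Why: Hydride reduction of the conjugated acid gives the allylic alcohol; the trisubstituted olefin and its Z geometry are not affected.

Step 14
Reactants: 22 (2Z)-2-methylbut-2-en-1-ol
Product: 23 [(2S,3R)-2,3-dimethyloxiran-2-yl]methanol
Conditions: Ti(OiPr)4 (10 mol %), L-(+)-diethyl tartrate (12 mol %), t-BuOOH, 4 Å MS, CH2Cl2, −20 °C
Reagents that add atoms: tert-butyl hydroperoxide, CC(C)(C)OO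
Why: Sharpless asymmetric epoxidation with the same facial sense as in step 5; the Z olefin gives the oxirane with CH2OH and the C3 methyl cis.

Step 15
Reactants: 23 [(2S,3R)-2,3-dimethyloxiran-2-yl]methanol
Product: 24 (2R,3R)-2,3-dimethyloxirane-2-carboxylic acid
Conditions: RuCl3 (cat.), NaIO4, MeCN–EtOAc–H2O, rt
Reagents that add atoms: water, O
Why: RuO4 generated in the flask oxidises the primary alcohol through the aldehyde hydrate to the acid; C2 is quaternary and cannot epimerise, and its descriptor changes from S to R only through CIP priorities.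

Step 16
Reactants: 24 (2R,3R)-2,3-dimethyloxirane-2-carboxylic acid; 20 (4R,5S)-4-[(1R)-1-hydroxy-2-{(2S,3R)-3-[2-(tert-butyldimethylsilyloxy)ethyl]-2-methyloxiran-2-yl}ethyl]-5-[(1Z)-2-iodoprop-1-en-1-yl]-3-methylideneoxolan-2-one
Product: 26 (1R)-2-{(2S,3R)-3-[2-(tert-butyldimethylsilyloxy)ethyl]-2-methyloxiran-2-yl}-1-{(2S,3R)-2-[(1Z)-2-iodoprop-1-en-1-yl]-4-methylidene-5-oxooxolan-3-yl}ethyl (2R,3R)-2,3-dimethyloxirane-2-carboxylate, via mixed anhydride 25 (not isolated)
Conditions: 2,4,6-Cl3C6H2COCl, Et3N, toluene, rt; then 20, DMAP, rt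
Reagents that add atoms: none
Why: Yamaguchi esterification; the mixed anhydride transfers the aliphatic acyl group through DMAP to the hindered C8 hydroxyl, and the acid has no α-hydrogen, so its configuration is safe.

Step 17
Reactants: 26 (1R)-2-{(2S,3R)-3-[2-(tert-butyldimethylsilyloxy)ethyl]-2-methyloxiran-2-yl}-1-{(2S,3R)-2-[(1Z)-2-iodoprop-1-en-1-yl]-4-methylidene-5-oxooxolan-3-yl}ethyl (2R,3R)-2,3-dimethyloxirane-2-carboxylate
Product: 27 (1R)-2-[(2S,3R)-3-(2-hydroxyethyl)-2-methyloxiran-2-yl]-1-{(2S,3R)-2-[(1Z)-2-iodoprop-1-en-1-yl]-4-methylidene-5-oxooxolan-3-yl}ethyl (2R,3R)-2,3-dimethyloxirane-2-carboxylate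
Conditions: Bu4NF, AcOH (1:1), THF, 0 °C to rt
Reagents that add atoms: none
Why: Fluoride cleaves the primary silyl ether; acetic acid buffering keeps the medium non-basic, so lactone, ester, methylene acceptor and oxiranes should survive.

Step 18
Reactants: 27 (1R)-2-[(2S,3R)-3-(2-hydroxyethyl)-2-methyloxiran-2-yl]-1-{(2S,3R)-2-[(1Z)-2-iodoprop-1-en-1-yl]-4-methylidene-5-oxooxolan-3-yl}ethyl (2R,3R)-2,3-dimethyloxirane-2-carboxylate
Product: 28 (1R)-2-[(2S,3R)-2-methyl-3-(2-oxoethyl)oxiran-2-yl]-1-{(2S,3R)-2-[(1Z)-2-iodoprop-1-en-1-yl]-4-methylidene-5-oxooxolan-3-yl}ethyl (2R,3R)-2,3-dimethyloxirane-2-carboxylate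
Conditions: Dess–Martin periodinane, NaHCO3, CH2Cl2, 0 °C
Reagents that add atoms: none
Why: Dess–Martin oxidation under bicarbonate buffer gives the C3 aldehyde without acid or base strong enough to open ring C; the β,γ-epoxy aldehyde is filtered and used crude at once.

Step 19
Reactants: 28 (1R)-2-[(2S,3R)-2-methyl-3-(2-oxoethyl)oxiran-2-yl]-1-{(2S,3R)-2-[(1Z)-2-iodoprop-1-en-1-yl]-4-methylidene-5-oxooxolan-3-yl}ethyl (2R,3R)-2,3-dimethyloxirane-2-carboxylate
Product: 29 (1R,3S,4Z,6R,7R,8R,10S)-1,10-epoxy-3-hydroxy-8-[(2R,3R)-2,3-dimethyloxirane-2-carbonyloxy]germacra-4,11(13)-dien-12,6-olide (CNP0268255.3)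
Conditions: CrCl2 (10 equiv), NiCl2 (cat.), DMSO, rt, 2 mM
Reagents that add atoms: none
Why: Nozaki–Hiyama–Kishi reaction; nickel inserts into the C4–I bond, the alkenyl group passes with retention to trivalent chromium and adds to the C3 aldehyde only, closing ring A with the Z olefin in place. C3 is set under substrate control in the ring-closing transition state, with the aldehyde hydrogen turned toward the cis C6 substituent and the oxygen on the ring periphery; the required 3S outcome is the point to be verified.

## Compound list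

1 | but-2-yn-1-ol | CC#CCO | starting material
2 | sodium 2,2-bis(2-methoxyethoxy)-3-methyl-2,5-dihydro-1,2-oxaaluminol-2-uide (cyclic alkenylaluminate) | CC1=CCO[Al-]1(OCCOC)OCCOC.[Na+] | intermediate (not isolated)
3 | (2Z)-3-iodobut-2-en-1-ol | C/C(I)=C/CO | intermediate
4 | (2Z)-3-iodobut-2-enal | C/C(I)=C/C=O | intermediate
5 | 3-[(tert-butyldimethylsilyl)oxy]propanal | O=CCCO[Si](C)(C)C(C)(C)C | starting material
6 | ethyl 2-[bis(2,2,2-trifluoroethoxy)phosphoryl]propanoate | CCOC(=O)C(C)P(=O)(OCC(F)(F)F)OCC(F)(F)F | starting material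
7 | ethyl (2Z)-5-[(tert-butyldimethylsilyl)oxy]-2-methylpent-2-enoate | CCOC(=O)/C(C)=C\CCO[Si](C)(C)C(C)(C)C | intermediate
8 | (2Z)-5-[(tert-butyldimethylsilyl)oxy]-2-methylpent-2-en-1-ol | OC/C(C)=C\CCO[Si](C)(C)C(C)(C)C | intermediate
9 | [(2S,3R)-3-{2-[(tert-butyldimethylsilyl)oxy]ethyl}-2-methyloxiran-2-yl]methanol | OC[C@]1(C)O[C@@H]1CCO[Si](C)(C)C(C)(C)C | intermediate
10 | [(2S,3R)-3-{2-[(tert-butyldimethylsilyl)oxy]ethyl}-2-methyloxiran-2-yl]methyl trifluoromethanesulfonate | FC(F)(F)S(=O)(=O)OC[C@]1(C)O[C@@H]1CCO[Si](C)(C)C(C)(C)C | intermediate (not isolated)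
11 | tert-butyldimethyl(2-{(2R,3S)-3-methyl-3-[3-(trimethylsilyl)prop-2-yn-1-yl]oxiran-2-yl}ethoxy)silane | C[Si](C)(C)C#CC[C@]1(C)O[C@@H]1CCO[Si](C)(C)C(C)(C)C | intermediate
12 | tert-butyldimethyl{2-[(2R,3S)-3-methyl-3-(prop-2-yn-1-yl)oxiran-2-yl]ethoxy}silane | C#CC[C@]1(C)O[C@@H]1CCO[Si](C)(C)C(C)(C)C | intermediate
13 | dicyclohexyl[(1E)-3-{(2S,3R)-3-[2-(tert-butyldimethylsilyloxy)ethyl]-2-methyloxiran-2-yl}prop-1-en-1-yl]borane | C1CCCCC1B(C2CCCCC2)/C=C/C[C@]3(C)O[C@@H]3CCO[Si](C)(C)C(C)(C)C | intermediate (not isolated)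
14 | methyl[(1E)-3-{(2S,3R)-3-[2-(tert-butyldimethylsilyloxy)ethyl]-2-methyloxiran-2-yl}prop-1-en-1-yl]zinc | C[Zn]/C=C/C[C@]1(C)O[C@@H]1CCO[Si](C)(C)C(C)(C)C | intermediate (not isolated)
15 | (2Z,4S,5E)-7-[(2S,3R)-3-{2-[(tert-butyldimethylsilyl)oxy]ethyl}-2-methyloxiran-2-yl]-2-iodohepta-2,5-dien-4-ol | O[C@H](/C=C(/C)I)/C=C/C[C@]1(C)O[C@@H]1CCO[Si](C)(C)C(C)(C)C | intermediate
16 | (1R,2Z)-1-[(2R,3R)-3-{[(2S,3R)-3-{2-[(tert-butyldimethylsilyl)oxy]ethyl}-2-methyloxiran-2-yl]methyl}oxiran-2-yl]-3-iodobut-2-en-1-ol (erythro epoxy alcohol) | O[C@H](/C=C(/C)I)[C@H]1O[C@@H]1C[C@]2(C)O[C@@H]2CCO[Si](C)(C)C(C)(C)C | intermediate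
17 | 2-(diethoxyphosphoryl)acetic acid | CCOP(=O)(OCC)CC(=O)O | starting material
18 | (1R,2Z)-1-[(2S,3R)-3-{[(2S,3R)-3-{2-[(tert-butyldimethylsilyl)oxy]ethyl}-2-methyloxiran-2-yl]methyl}oxiran-2-yl]-3-iodobut-2-en-1-yl 2-(diethoxyphosphoryl)acetate | CCOP(=O)(OCC)CC(=O)O[C@H](/C=C(/C)I)[C@H]1O[C@@H]1C[C@]2(C)O[C@@H]2CCO[Si](C)(C)C(C)(C)C | intermediate
19 | diethyl {(4R,5S)-4-[(1R)-1-hydroxy-2-{(2S,3R)-3-[2-(tert-butyldimethylsilyloxy)ethyl]-2-methyloxiran-2-yl}ethyl]-5-[(1Z)-2-iodoprop-1-en-1-yl]-2-oxooxolan-3-yl}phosphonate (C11 epimers) | CCOP(=O)(OCC)C1C(=O)O[C@H](/C=C(/C)I)[C@H]1[C@H](O)C[C@]2(C)O[C@@H]2CCO[Si](C)(C)C(C)(C)C | intermediate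
20 | (4R,5S)-4-[(1R)-1-hydroxy-2-{(2S,3R)-3-[2-(tert-butyldimethylsilyloxy)ethyl]-2-methyloxiran-2-yl}ethyl]-5-[(1Z)-2-iodoprop-1-en-1-yl]-3-methylideneoxolan-2-one | C=C1C(=O)O[C@H](/C=C(/C)I)[C@H]1[C@H](O)C[C@]2(C)O[C@@H]2CCO[Si](C)(C)C(C)(C)C | intermediate
21 | angelic acid, (2Z)-2-methylbut-2-enoic acid | C/C=C(/C)C(=O)O | starting material
22 | (2Z)-2-methylbut-2-en-1-ol | C/C=C(/C)CO | intermediate
23 | [(2S,3R)-2,3-dimethyloxiran-2-yl]methanol | OC[C@]1(C)O[C@@H]1C | intermediate
24 | (2R,3R)-2,3-dimethyloxirane-2-carboxylic acid | OC(=O)[C@]1(C)O[C@@H]1C | intermediate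
25 | (2R,3R)-2,3-dimethyloxirane-2-carboxylic 2,4,6-trichlorobenzoic anhydride | O=C(OC(=O)[C@]1(C)O[C@@H]1C)c1c(Cl)cc(Cl)cc1Cl | intermediate (not isolated)
26 | (1R)-2-{(2S,3R)-3-[2-(tert-butyldimethylsilyloxy)ethyl]-2-methyloxiran-2-yl}-1-{(2S,3R)-2-[(1Z)-2-iodoprop-1-en-1-yl]-4-methylidene-5-oxooxolan-3-yl}ethyl (2R,3R)-2,3-dimethyloxirane-2-carboxylate | C=C1C(=O)O[C@H](/C=C(/C)I)[C@H]1[C@H](OC(=O)[C@]3(C)O[C@@H]3C)C[C@]2(C)O[C@@H]2CCO[Si](C)(C)C(C)(C)C | intermediate
27 | (1R)-2-[(2S,3R)-3-(2-hydroxyethyl)-2-methyloxiran-2-yl]-1-{(2S,3R)-2-[(1Z)-2-iodoprop-1-en-1-yl]-4-methylidene-5-oxooxolan-3-yl}ethyl (2R,3R)-2,3-dimethyloxirane-2-carboxylate | C=C1C(=O)O[C@H](/C=C(/C)I)[C@H]1[C@H](OC(=O)[C@]3(C)O[C@@H]3C)C[C@]2(C)O[C@@H]2CCO | intermediate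
28 | (1R)-2-[(2S,3R)-2-methyl-3-(2-oxoethyl)oxiran-2-yl]-1-{(2S,3R)-2-[(1Z)-2-iodoprop-1-en-1-yl]-4-methylidene-5-oxooxolan-3-yl}ethyl (2R,3R)-2,3-dimethyloxirane-2-carboxylate | C=C1C(=O)O[C@H](/C=C(/C)I)[C@H]1[C@H](OC(=O)[C@]3(C)O[C@@H]3C)C[C@]2(C)O[C@@H]2CC=O | intermediate
29 | (1R,3S,4Z,6R,7R,8R,10S)-1,10-epoxy-3-hydroxy-8-[(2R,3R)-2,3-dimethyloxirane-2-carbonyloxy]germacra-4,11(13)-dien-12,6-olide (CNP0268255.3) | C=C1C(=O)O[C@@H]2/C=C(/C)[C@@H](O)C[C@H]3O[C@@]3(C)C[C@@H](OC(=O)[C@]3(C)O[C@@H]3C)[C@@H]12 | target

## Step count and least certain steps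

Total: 19 steps. Longest linear sequence: 14 steps (5 and 6 to 29 through steps 3–12 and 16–19). Enal 4 (steps 1–2) and acid 24 (steps 13–15) are side branches.

**Step 11 (key step).**
- Risk: closure at the enolate oxygen, or no closure at all. The five-membered ring must form through the s-trans ester, with limited overlap between the carbanion and the C7–O σ* orbital. If warming is needed, the C8 alkoxide may start to attack phosphorus or C12.
- Fallback: set out from 16 and return at 20. Esterify 16 with malonic acid (DCC, MeCN) to the hydrogen malonate F1. Two equivalents of NaN(SiMe3)2 give a dianion whose exocyclic carboxylate forces reaction at carbon and raises nucleophilicity; the same 5-exo opening gives the α-carboxy lactone F2. Decarboxylative Mannich methylenation of F2 with Eschenmoser's salt (Me2N=CH2 I, Et3N) gives 20 without the phosphonate.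

**Step 19.**
- Risk: slow ring closure against protodemetalation or oligomerisation, β-elimination of the β,γ-epoxy aldehyde during the long reaction, and low or reversed facial selectivity at C3, since that selectivity rests only on the conformation of the closing ring.
- Fallback: set out from 29 as obtained (C3 epimers) and return at 29. Oxidise with Dess–Martin periodinane to the C3 ketone F3, then reduce under reagent control with (R)-2-methyl-CBS-oxazaborolidine and catecholborane at −78 °C. By the usual model, with the alkenyl group as the large substituent, this should deliver the 3S alcohol.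

**Step 6.**
- Risk: sluggish displacement at the carbon next to the fully substituted oxirane carbon, and loss of the triflate through participation of the oxirane oxygen before the acetylide arrives.
- Fallback: set out from 8 and return at 11. Convert 8 (CBr4, PPh3) to the allylic bromide F4 and couple it with Me3SiC≡CMgBr under CuBr·SMe2 catalysis to the skipped enyne F5. Epoxidise F5 by Shi epoxidation with the D-fructose-derived ketone (KHSO5, K2CO3 buffer, MeCN–dimethoxymethane, 0 °C). The spiro transition-state model assigns this ketone to the 10S,1R oxirane, so 11 results, with the stereocentres now under dioxirane control.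

**Step 8.**
- Risk: weak facial discrimination by the amino alcohol on this Z β-iodo enal, isomerisation of the enal by the Lewis-acidic zinc species, and attack of boron or zinc species on the oxirane.
- Fallback: set out from 12 and 4 and return at 16. Run the alkenylzinc addition without ligand to give 15 together with its C6 epimer F6, and let step 9 act as a kinetic resolution in which only 15 is epoxidised to 16. Oxidise recovered F6 with MnO2 to the dienone F7, reduce it (NaBH4, CeCl3) back to the epimer mixture and resubmit.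

**Step 12.**
- Risk: base-promoted migration of the lactone from O6 to the free O8, or conjugate addition to the new acceptor, while the C8 hydroxyl is unprotected.
- Fallback: set out from 19 and return at 26. Acylate 19 with 24 under the conditions of step 16 to the C8 ester F8, then carry out the formaldehyde olefination on F8. This gives 26 directly and leaves no free hydroxyl in the basic step.

## Further compounds

F1 | step 11 | (1R,2Z)-1-[(2S,3R)-3-{[(2S,3R)-3-{2-[(tert-butyldimethylsilyl)oxy]ethyl}-2-methyloxiran-2-yl]methyl}oxiran-2-yl]-3-iodobut-2-en-1-yl hydrogen malonate | OC(=O)CC(=O)O[C@H](/C=C(/C)I)[C@H]1O[C@@H]1C[C@]2(C)O[C@@H]2CCO[Si](C)(C)C(C)(C)C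
F2 | step 11 | (4R,5S)-4-[(1R)-1-hydroxy-2-{(2S,3R)-3-[2-(tert-butyldimethylsilyloxy)ethyl]-2-methyloxiran-2-yl}ethyl]-5-[(1Z)-2-iodoprop-1-en-1-yl]-2-oxooxolane-3-carboxylic acid (C3 epimers) | OC(=O)C1C(=O)O[C@H](/C=C(/C)I)[C@H]1[C@H](O)C[C@]2(C)O[C@@H]2CCO[Si](C)(C)C(C)(C)C
F3 | step 19 | (1R,4Z,6R,7R,8R,10S)-1,10-epoxy-3-oxo-8-[(2R,3R)-2,3-dimethyloxirane-2-carbonyloxy]germacra-4,11(13)-dien-12,6-olide | C=C1C(=O)O[C@@H]2/C=C(/C)C(=O)C[C@H]3O[C@@]3(C)C[C@@H](OC(=O)[C@]3(C)O[C@@H]3C)[C@@H]12
F4 | step 6 | {[(3Z)-5-bromo-4-methylpent-3-en-1-yl]oxy}(tert-butyl)dimethylsilane | BrC/C(C)=C\CCO[Si](C)(C)C(C)(C)C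
F5 | step 6 | tert-butyldimethyl{[(3Z)-4-methyl-7-(trimethylsilyl)hept-3-en-6-yn-1-yl]oxy}silane | C[Si](C)(C)C#CC/C(C)=C\CCO[Si](C)(C)C(C)(C)C
F6 | step 8 | (2Z,4R,5E)-7-[(2S,3R)-3-{2-[(tert-butyldimethylsilyl)oxy]ethyl}-2-methyloxiran-2-yl]-2-iodohepta-2,5-dien-4-ol | O[C@@H](/C=C(/C)I)/C=C/C[C@]1(C)O[C@@H]1CCO[Si](C)(C)C(C)(C)C
F7 | step 8 | (2Z,5E)-7-[(2S,3R)-3-{2-[(tert-butyldimethylsilyl)oxy]ethyl}-2-methyloxiran-2-yl]-2-iodohepta-2,5-dien-4-one | O=C(/C=C(/C)I)/C=C/C[C@]1(C)O[C@@H]1CCO[Si](C)(C)C(C)(C)C
F8 | step 12 | (1R)-2-{(2S,3R)-3-[2-(tert-butyldimethylsilyloxy)ethyl]-2-methyloxiran-2-yl}-1-{(2S,3R)-4-(diethoxyphosphoryl)-2-[(1Z)-2-iodoprop-1-en-1-yl]-5-oxooxolan-3-yl}ethyl (2R,3R)-2,3-dimethyloxirane-2-carboxylate (C11 epimers) | CCOP(=O)(OCC)C1C(=O)O[C@H](/C=C(/C)I)[C@H]1[C@H](OC(=O)[C@]3(C)O[C@@H]3C)C[C@]2(C)O[C@@H]2CCO[Si](C)(C)C(C)(C)C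
A1 | alternative 1 | ring A C6 alcohol with the C11=C13 methylene, C3 and C12 tert-butyldimethylsilyl ethers and C8 4-methoxybenzyl ether | O[C@@H]1/C=C(/C)[C@@H](O[Si](C)(C)C(C)(C)C)C[C@H]2O[C@@]2(C)C[C@@H](OCc3ccc(OC)cc3)[C@H]1C(=C)CO[Si](C)(C)C(C)(C)C
A2 | alternative 2 | C3 tert-butyldimethylsilyl ether of 29 | C=C1C(=O)O[C@@H]2/C=C(/C)[C@@H](O[Si](C)(C)C(C)(C)C)C[C@H]3O[C@@]3(C)C[C@@H](OC(=O)[C@]3(C)O[C@@H]3C)[C@@H]12
A3 | alternative 3 | ring A β-hydroxy ketone lactone with C10 ketone, C8 hydroxyl, C1 triethylsilyl ether and C3 tert-butyldimethylsilyl ether | C1C(=O)O[C@@H]2/C=C(/C)[C@@H](O[Si](C)(C)C(C)(C)C)C[C@H](O[Si](CC)(CC)CC)C(=O)C[C@@H](O)[C@@H]12
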